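## Retrosynthetic overview
1. 19 ⇒ 17 + 18. Key step, done last: the C15–O bond is made by Mitsunobu displacement with unprotected caffeic acid.
2. 17 ⇒ 15 (C8=O → C8=CH2, C15 ester → CH2OH). 15 ⇒ 8 + CH3 (to C10) + 13 (C9–C11), a one-pot conjugate methylation/alkylation that creates the cis ring fusion.
3. 8 ⇒ 7 by a carboxylate-directed 1,3-proton shift that sets C5 (new step). 7 ⇒ 5 by Birch reduction.
4. 5 ⇒ 1 (methylenation, asymmetric hydrovinylation sets C4, vinyl → CO2H). 13 ⇒ 9, which brings C13.
5. Rings: none is closed. Rings A and B are bought together in 1, and ring B is dearomatised in step 4.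

Assumption: the SMILES is read literally as (4S,5S,9R,10R,13S) in labdane numbering. H-5, H-9, CH3-20 and CO2H-19 all lie on one face (β), so this is an A/B-cis, 9-epi labdane and not the natural trans series. Labdane numbering and α/β (β = face of CH3-20) are used below.

## Route

**Step 1**
Reactants: 1 6-methoxy-1-tetralone
Product: 2 6-methoxy-1-methylidene-1,2,3,4-tetrahydronaphthalene
Conditions: Ph3PCH3Br, KN(SiMe3)2, THF, 0 → 23 °C
Reagents that add atoms: methyltriphenylphosphonium bromide C[P+](c1ccccc1)(c1ccccc1)c1ccccc1.[Br-]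
Why: Wittig methylenation of an aryl ketone, with no stereocentre formed.

**Step 2**
Reactants: 2 6-methoxy-1-methylidene-1,2,3,4-tetrahydronaphthalene
Product: 3 (R)-1-ethenyl-6-methoxy-1-methyl-1,2,3,4-tetrahydronaphthalene
Conditions: ethylene (1 atm), [Ni(C3H5)Br]2 (2 mol %), BINOL/bis(1-phenylethyl)amine phosphoramidite (4 mol %, the antipode that delivers R), NaB[3,5-(CF3)2C6H3]4, CH2Cl2, −70 °C
Reagents that add atoms: ethylene C=C
Why: In this asymmetric hydrovinylation of a 1-methylidene-tetralin, the cationic nickel hydride adds Markovnikov to give the tertiary benzylic alkylnickel, ethylene insertion and β-hydride loss follow, and the ligand fixes the face, setting quaternary C4.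

**Step 3**
Reactants: 3 (R)-1-ethenyl-6-methoxy-1-methyl-1,2,3,4-tetrahydronaphthalene
Product: 5 (S)-6-methoxy-1-methyl-1,2,3,4-tetrahydronaphthalene-1-carboxylic acid, via aldehyde 4 (not isolated)
Conditions: O3, CH2Cl2/MeOH, −78 °C; Me2S; concentrate; NaClO2, NaH2PO4, 2-methylbut-2-ene, tBuOH/H2O, 23 °C
Reagents that add atoms: ozone [O-][O+]=O; sodium chlorite [Na+].[O-]Cl=O
Why: Ozonolysis takes the vinyl group faster than the anisole ring and Pinnick oxidation then gives the acid, while C4 is untouched and its descriptor changes from R to S only through CIP priorities.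

**Step 4**
Reactants: 5 (S)-6-methoxy-1-methyl-1,2,3,4-tetrahydronaphthalene-1-carboxylic acid
Product: 7 (S)-1-methyl-6-oxo-1,2,3,4,5,6,7,8-octahydronaphthalene-1-carboxylic acid, via enol ether 6 (not isolated)
Conditions: Li, NH3(l)/THF/tBuOH, −78 → −33 °C; NH4Cl; then (CO2H)2, THF/H2O, 0 °C
Reagents that add atoms: water O
Why: Birch reduction gives the 2,5-dihydroanisole with the tetrasubstituted C5=C10 bond (the carboxylate is inert), and oxalic acid cleaves only the enol ether, stopping at the unconjugated ketone as in the 19-nor-steroid series, with C4 untouched.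

**Step 5**
Reactants: 7 (S)-1-methyl-6-oxo-1,2,3,4,5,6,7,8-octahydronaphthalene-1-carboxylic acid
Product: 8 (1S,8aS)-1-methyl-6-oxo-1,2,3,4,6,7,8,8a-octahydronaphthalene-1-carboxylic acid
Conditions: Me2N(CH2)3NH2 (20 mol %), toluene, 0 °C, stopped at full conversion; 1 M HCl wash
Reagents that add atoms: none
Why: Proposed new method: carboxylate-directed, diamine-catalysed 1,3-proton shift, in which the primary amine condenses with the unhindered C8 ketone and loss of the doubly activated H-9 gives the dienamine N–C8=C9–C10=C5; its γ-carbon C5 is then protonated by the tethered Me2NH+ arm, which a salt bridge to the C19 carboxylate holds on the β face and which also attacks anti to the pseudo-axial C18 methyl (the flat carboxylate takes the pseudo-equatorial site next to C6 to relieve A(1,2) strain), so H-5 arrives syn to CO2H (5S), and the conjugated iminium ion hydrolyses faster than 8 re-enters the cycle, so the ratio is kinetic; the closest known reaction type is the primary–tertiary diamine (dienamine/iminium, ammonium γ-protonation) isomerisation of Birch-derived β,γ-unsaturated cyclohexenones to γ-stereogenic enones, which has not been shown for a ring-fusion tetrasubstituted olefin, next to a quaternary centre, or with direction by a substrate carboxylate.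

**Step 6**
Reactants: 9 methyl hydrogen (R)-3-methylglutarate
Product: 11 (S)-4-methyloxan-2-one, via hydroxy acid 10 (not isolated)
Conditions: LiEt3BH (3.2 equiv), THF, 0 °C; then 2 M HCl, 23 °C
Reagents that add atoms: none
Why: This chemoselective hydride reduction first turns the acid into an unreactive lithium carboxylate, then takes the ester to the alcohol, and acid closes the δ-lactone, with the C13 stereocentre not involved.

**Step 7**
Reactants: 11 (S)-4-methyloxan-2-one
Product: 13 methyl (R)-5-iodo-3-methylpentanoate, via silyl ester 12 (not isolated)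
Conditions: Me3SiI, CH2Cl2, 23 °C; then MeOH
Reagents that add atoms: iodotrimethylsilane C[Si](C)(C)I; methanol CO
Why: In this silyl-iodide lactone opening, O-silylation is followed by SN2 attack of iodide at the O–CH2 carbon, methanol converts the silyl ester into the methyl ester, and the stereocentre is untouched (S becomes R only through CIP priorities).

**Step 8**
Reactants: 8 (1S,8aS)-1-methyl-6-oxo-1,2,3,4,6,7,8,8a-octahydronaphthalene-1-carboxylic acid; 13 methyl (R)-5-iodo-3-methylpentanoate
Product: 15 15-methyl hydrogen (13S)-8-oxo-17-nor-5βH,9βH-labdane-15,19-dioate, via dilithium enolate 14 (not isolated)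
Conditions: Me2CuLi (2.2 equiv, from CuBr·SMe2 and MeLi), Et2O, −40 → 0 °C; 13 (1.5 equiv), DMPU/THF, −20 → 23 °C; NH4Cl, HCl; then NaOMe, MeOH, 23 °C
Reagents that add atoms: methyllithium (delivered as Me2CuLi) [Li]C
Why: Tandem cuprate conjugate addition and enolate alkylation, in which methyl adds to C10 cis to H-5 (the usual cis-angular methylation of Δ9-8-oxo-octalones, reinforced here because the axial C18 methyl closes the α face), the regiodefined enolate is alkylated at C9, and methoxide equilibration puts the chain equatorial (9α, H-9β) in the only low-energy chair–chair form, the one with quaternary C4 equatorial on ring B.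

**Step 9**
Reactants: 15 15-methyl hydrogen (13S)-8-oxo-17-nor-5βH,9βH-labdane-15,19-dioate
Product: 16 15-methyl hydrogen (13S)-5βH,9βH-labd-8(17)-ene-15,19-dioate
Conditions: Ph3PCH3Br (4 equiv), KN(SiMe3)2 (3.8 equiv), THF/toluene, 23 → 60 °C
Reagents that add atoms: methyltriphenylphosphonium bromide C[P+](c1ccccc1)(c1ccccc1)c1ccccc1.[Br-]
Why: Wittig methylenation as practised on 8-oxo-17-norlabdanes, where C9 already holds its thermodynamic configuration so the basic ylide cannot erode it, and the carboxylate and methyl ester are spectators.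

**Step 10**
Reactants: 16 15-methyl hydrogen (13S)-5βH,9βH-labd-8(17)-ene-15,19-dioate
Product: 17 (13S)-15-hydroxy-5βH,9βH-labd-8(17)-en-19-oic acid
Conditions: LiEt3BH (3.3 equiv), THF, 0 °C; 1 M HCl
Reagents that add atoms: none
Why: In this chemoselective ester reduction the reagent deprotonates CO2H (giving H2 and inert Et3B, so no free BH3 can hydroborate the olefin), reduces the open methyl ester, and leaves the hindered axial lithium carboxylate alone.

**Step 11 (key step)**
Reactants: 17 (13S)-15-hydroxy-5βH,9βH-labd-8(17)-en-19-oic acid; 18 caffeic acid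
Product: 19 (13S)-15-[(E)-3-(3,4-dihydroxyphenyl)prop-2-enoyloxy]-5βH,9βH-labd-8(17)-en-19-oic acid
Conditions: 18 (3 equiv), PPh3 (1.3 equiv), DIAD (1.3 equiv, slow addition), THF, 0 → 23 °C
Reagents that add atoms: none
Why: In this Mitsunobu esterification the betaine is protonated by the most acidic and most abundant acid (caffeic acid), the primary C15 alcohol becomes the alkoxyphosphonium ion and caffeate displaces Ph3PO at C15, while the phenols (pKa about 9) and the hindered, less acidic C19 acid stay out, no stereocentre is touched and the E olefin is kept.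

## Compound list
1 | 6-methoxy-1-tetralone | COc1ccc2c(c1)CCCC2=O | starting material
2 | 6-methoxy-1-methylidene-1,2,3,4-tetrahydronaphthalene | C=C1CCCc2cc(OC)ccc21 | intermediate
3 | (R)-1-ethenyl-6-methoxy-1-methyl-1,2,3,4-tetrahydronaphthalene | COc1ccc2c(c1)CCC[C@]2(C)C=C | intermediate
4 | (S)-6-methoxy-1-methyl-1,2,3,4-tetrahydronaphthalene-1-carbaldehyde | COc1ccc2c(c1)CCC[C@]2(C)C=O | intermediate
5 | (S)-6-methoxy-1-methyl-1,2,3,4-tetrahydronaphthalene-1-carboxylic acid | COc1ccc2c(c1)CCC[C@]2(C)C(=O)O | intermediate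
6 | (S)-6-methoxy-1-methyl-1,2,3,4,5,8-hexahydronaphthalene-1-carboxylic acid | COC1=CCC2=C(C1)CCC[C@]2(C)C(=O)O | intermediate
7 | (S)-1-methyl-6-oxo-1,2,3,4,5,6,7,8-octahydronaphthalene-1-carboxylic acid (C5=C10 olefin) | O=C1CCC2=C(C1)CCC[C@]2(C)C(=O)O | intermediate
8 | (1S,8aS)-1-methyl-6-oxo-1,2,3,4,6,7,8,8a-octahydronaphthalene-1-carboxylic acid (H-5 cis to CO2H) | O=C1CC[C@H]2C(=C1)CCC[C@]2(C)C(=O)O | intermediate
9 | methyl hydrogen (R)-3-methylglutarate | COC(=O)C[C@H](C)CC(=O)O | starting material
10 | (S)-5-hydroxy-3-methylpentanoic acid | OCC[C@H](C)CC(=O)O | intermediate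
11 | (S)-4-methyloxan-2-one | O=C1C[C@@H](C)CCO1 | intermediate
12 | trimethylsilyl (R)-5-iodo-3-methylpentanoate | ICC[C@H](C)CC(=O)O[Si](C)(C)C | intermediate
13 | methyl (R)-5-iodo-3-methylpentanoate | ICC[C@H](C)CC(=O)OC | intermediate
14 | dilithium C8-enolate/C19-carboxylate of the cis-fused 10β-methyl decalone (H-5β) | [Li+].[Li+].[O-]C=1CC[C@H]2[C@](C)(CCC[C@]2(C)C(=O)[O-])C=1 | intermediate
15 | 15-methyl hydrogen (13S)-8-oxo-17-nor-5βH,9βH-labdane-15,19-dioate (cis-decalone; H-5, H-9, CH3-20, CO2H-19 all β; chain 9α) | O=C1CC[C@H]2[C@](C)(CCC[C@]2(C)C(=O)O)[C@@H]1CC[C@H](C)CC(=O)OC | intermediate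
16 | 15-methyl hydrogen (4S,5S,9R,10R,13S)-labd-8(17)-ene-15,19-dioate | C=C1CC[C@H]2[C@](C)(CCC[C@]2(C)C(=O)O)[C@@H]1CC[C@H](C)CC(=O)OC | intermediate
17 | (4S,5S,9R,10R,13S)-15-hydroxylabd-8(17)-en-19-oic acid (5,9-di-epi-imbricatolic acid) | C=C1CC[C@H]2[C@](C)(CCC[C@]2(C)C(=O)O)[C@@H]1CC[C@H](C)CCO | intermediate
18 | caffeic acid, (E)-3-(3,4-dihydroxyphenyl)prop-2-enoic acid | OC(=O)/C=C/c1ccc(O)c(O)c1 | starting material
19 | (4S,5S,9R,10R,13S)-15-(E-caffeoyloxy)labd-8(17)-en-19-oic acid | C=C1CC[C@H]2[C@](C)(CCC[C@]2(C)C(=O)O)[C@@H]1CC[C@H](C)CCOC(=O)/C=C/c1ccc(O)c(O)c1 | target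

## Step count and risks
Total steps: 11. Longest linear sequence: 9 (steps 1–5 and 8–11).

**Step 5 (new step).** The selectivity may be low, or it may drift towards the roughly 1:1 thermodynamic ratio. The fallback obtains C5 by equilibration and recycling instead of by control. It sets out from 7 and returns at 8. Treatment of 7 with 1 M HCl in MeOH at 23 °C is the classical conjugation of Birch-derived β,γ-enones. It gives a mixture of 8 and its C5 epimer (1S,8aR)-1-methyl-6-oxo-1,2,3,4,6,7,8,8a-octahydronaphthalene-1-carboxylic acid F1. The two diastereomers are separated by chromatography or as dicyclohexylammonium salts, and F1 is returned to the same acid bath.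

**Step 8.** The hindered enone may react slowly. Enolate 14, which sits next to quaternary C10, may be alkylated sluggishly by an unactivated iodide, and carboxylate O-alkylation may compete. The fallback makes C9–C11 by an aldol reaction instead of an SN2 alkylation. It sets out from 8 and 13 and returns at 15.
- Kornblum oxidation of 13 (DMSO, NaHCO3, 100 °C) gives methyl (S)-3-methyl-5-oxopentanoate F2.
- 8 is converted into 14 as above. ZnCl2 and F2 are added at −78 °C to give 15-methyl hydrogen (13S)-11-hydroxy-8-oxo-17-nor-5βH-labdane-15,19-dioate F3 as a mixture at C9 and C11.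
- TsOH in hot toluene dehydrates it to 15-methyl hydrogen (13S)-8-oxo-17-nor-5βH-labd-9(11)-ene-15,19-dioate F4.
- H2 over Pd/C saturates the only C=C bond, and NaOMe/MeOH equilibrates C9 to give 15.

**Step 11.** Self-esterification through the C19 acid, or phenol alkylation, may lower the yield. The fallback makes the C15–O bond by acylation and builds the cinnamate olefin last. It sets out from 17 and returns at 19. Heating 17 with Meldrum's acid in toluene opens the dioxanedione at the primary alcohol and gives (13S)-15-(carboxyacetoxy)-5βH,9βH-labd-8(17)-en-19-oic acid F5. Knoevenagel–Doebner condensation of F5 with 3,4-dihydroxybenzaldehyde (pyridine, catalytic piperidine, 50 °C) gives 19 with the E olefin.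

## Further compounds
F1 | step 5 | (1S,8aR)-1-methyl-6-oxo-1,2,3,4,6,7,8,8a-octahydronaphthalene-1-carboxylic acid | O=C1CC[C@@H]2C(=C1)CCC[C@]2(C)C(=O)O
F2 | step 8 | methyl (S)-3-methyl-5-oxopentanoate | O=CC[C@H](C)CC(=O)OC
F3 | step 8 | 15-methyl hydrogen (13S)-11-hydroxy-8-oxo-17-nor-5βH-labdane-15,19-dioate (mixture at C9 and C11) | O=C1CC[C@H]2[C@](C)(CCC[C@]2(C)C(=O)O)C1C(O)C[C@H](C)CC(=O)OC
F4 | step 8 | 15-methyl hydrogen (13S)-8-oxo-17-nor-5βH-labd-9(11)-ene-15,19-dioate | O=C1CC[C@H]2[C@](C)(CCC[C@]2(C)C(=O)O)C1=CC[C@H](C)CC(=O)OC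
F5 | step 11 | (13S)-15-(carboxyacetoxy)-5βH,9βH-labd-8(17)-en-19-oic acid | C=C1CC[C@H]2[C@](C)(CCC[C@]2(C)C(=O)O)[C@@H]1CC[C@H](C)CCOC(=O)CC(=O)O
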